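**Retrosynthetic overview**
- The target comes from the annulation product by one acidic operation that removes two methoxymethyl (MOM) ethers and one triethylsilyl (TES) ether.
- Key disconnection: C3a–C3 and C7a–O1 of the dihydrofuran ring, formed together by palladium/norbornene annulation of an ortho-acyl aryl iodide with an (S)-epoxide. This is the only ring closure of the route; both benzene rings are bought.
- Aryl iodide: 5-iodoresorcinol is acylated next to iodine (Friedel–Crafts) with 3-(4-methoxyphenyl)propanoic acid; the prenyl group enters through a 1,1-dimethylpropargyl ether, semihydrogenation and Claisen rearrangement; then MOM protection.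
- Epoxide: methyl (S)-glycerate acetonide, double methyl Grignard addition, acetonide hydrolysis, primary tosylation, ring closure, silylation; the C2–O bond of the glycerate is never broken.
- Feature on which the strategy rests: the 2-substituted 2,3-dihydrobenzofuran ring, O1–C2(H)(CMe2OH)–C3H2 fused at C3a/C7a, whose O1–C2–C3 unit maps atom for atom onto a terminal epoxide, with the C7 acyl group serving as ortho blocker.

Key step: step 12

Remark on the chemistry: the aryl iodide is assembled without metalating an iodoarene, because hindered amide bases are expected to deprotonate beside iodine (aryne formation, iodine migration) and not between the two ethers. The acyl group is therefore placed by electrophilic substitution and the prenyl group by a sigmatropic shift.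

**Route**

Step 1
Reactants: 1 1-iodo-3,5-dimethoxybenzene
Product: 2 5-iodobenzene-1,3-diol (5-iodoresorcinol)
Conditions: BBr3 (2.5 equiv), CH2Cl2, −78 °C to rt; then H2O
Reagents that add atoms: none
Why: BBr3 demethylation of aryl methyl ethers (Lewis acid ether cleavage) should free both phenols, the iodine sitting meta to both oxygens and therefore not prone to protodeiodination.

Step 2
Reactants: 2 5-iodobenzene-1,3-diol; 3 3-(4-methoxyphenyl)propanoic acid
Product: 4 1-(2,4-dihydroxy-6-iodophenyl)-3-(4-methoxyphenyl)propan-1-one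
Conditions: BF3·OEt2 (as solvent), 85 °C; then aq. NaOAc
Reagents that add atoms: none
Why: Friedel–Crafts acylation of a resorcinol with a carboxylic acid in BF3·OEt2 (O-acylation and Fries-type shift) is expected at the ring carbon para to one hydroxyl and ortho to the other, next to iodine, as with other 5-substituted resorcinols, the anisole ring of 3 being far less nucleophilic.

Step 3
Reactants: 4 1-(2,4-dihydroxy-6-iodophenyl)-3-(4-methoxyphenyl)propan-1-one
Product: 5 1-[2-hydroxy-6-iodo-4-(2-methylbut-3-yn-2-yloxy)phenyl]-3-(4-methoxyphenyl)propan-1-one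
Conditions: 3-chloro-3-methylbut-1-yne (1.2 equiv), DBU (1.2 equiv), CuCl2·2H2O (cat.), MeCN, 0 °C
Reagents that add atoms: 3-chloro-3-methylbut-1-yne, CC(C)(Cl)C#C
Why: copper-catalysed O-propargylation of a phenol with a tertiary propargylic chloride should take place only at the 4-hydroxyl, because the 2-hydroxyl is tied up in a hydrogen bond to the ketone and is much less acidic, and at 0 °C the aryl iodide does not couple with the alkyne.

Step 4
Reactants: 5 1-[2-hydroxy-6-iodo-4-(2-methylbut-3-yn-2-yloxy)phenyl]-3-(4-methoxyphenyl)propan-1-one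
Product: 6 1-[2-hydroxy-6-iodo-4-(2-methylbut-3-en-2-yloxy)phenyl]-3-(4-methoxyphenyl)propan-1-one
Conditions: H2 (1 atm, 1 equiv uptake), Pd/CaCO3 poisoned with Pb(OAc)2 (Lindlar catalyst), quinoline, EtOAc, rt
Reagents that add atoms: none
Why: Lindlar semihydrogenation should reduce the terminal alkyne to the vinyl group well before the poisoned palladium surface attacks the aryl iodide or the ketone, provided the uptake is stopped at one equivalent.

Step 5
Reactants: 6 1-[2-hydroxy-6-iodo-4-(2-methylbut-3-en-2-yloxy)phenyl]-3-(4-methoxyphenyl)propan-1-one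
Product: 7 1-[2,4-dihydroxy-6-iodo-3-(3-methylbut-2-en-1-yl)phenyl]-3-(4-methoxyphenyl)propan-1-one
Conditions: N,N-diethylaniline, 130 °C
Reagents that add atoms: none
Why: aromatic Claisen rearrangement ([3,3] shift and tautomerisation) of the 1,1-dimethylallyl ether delivers a linear prenyl group to an ortho carbon, and migration to C3 between the two oxygens is expected because the chelated ortho-hydroxy ketone fixes the C3–C4 double bond and the bulky iodine shields C5.

Step 6
Reactants: 7 1-[2,4-dihydroxy-6-iodo-3-(3-methylbut-2-en-1-yl)phenyl]-3-(4-methoxyphenyl)propan-1-one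
Product: 8 1-[6-iodo-2,4-bis(methoxymethoxy)-3-(3-methylbut-2-en-1-yl)phenyl]-3-(4-methoxyphenyl)propan-1-one
Conditions: NaH (2.2 equiv), MOMCl (2.5 equiv), DMF, 0 °C to rt
Reagents that add atoms: chloromethyl methyl ether, COCCl
Why: Williamson-type O-alkylation of both sodium phenoxides with MOMCl should give the bis-acetal, the phenols being deprotonated far ahead of the ketone α-position when the base is limited to the amount needed for two phenols.

Step 7
Reactants: 9 methyl (S)-2,2-dimethyl-1,3-dioxolane-4-carboxylate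
Product: 11 (S)-2-(2,2-dimethyl-1,3-dioxolan-4-yl)propan-2-ol, via 1-[(S)-2,2-dimethyl-1,3-dioxolan-4-yl]ethan-1-one 10 (not isolated)
Conditions: MeMgBr (2.5 equiv), THF, 0 °C; then aq. NH4Cl
Reagents that add atoms: methylmagnesium bromide, C[Mg]Br
Why: double Grignard addition to the ester should give the tertiary alcohol, the intermediate ketone being trapped by the second equivalent faster than it enolises, so that the oxygen-bearing stereocentre of the glycerate is carried over unchanged.

Step 8
Reactants: 11 (S)-2-(2,2-dimethyl-1,3-dioxolan-4-yl)propan-2-ol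
Product: 12 (S)-3-methylbutane-1,2,3-triol
Conditions: AcOH/H2O (4:1), 40 °C; evaporation
Reagents that add atoms: none
Why: acid-catalysed acetonide hydrolysis releases the 1,2-diol without breaking any bond to the stereocentre, and the water-soluble triol is isolated simply by evaporation.

Step 9
Reactants: 12 (S)-3-methylbutane-1,2,3-triol
Product: 13 (S)-2,3-dihydroxy-3-methylbutyl 4-methylbenzenesulfonate
Conditions: TsCl (1.05 equiv), Et3N, Bu2SnO (2 mol%), CH2Cl2, 0 °C to rt
Reagents that add atoms: 4-methylbenzenesulfonyl chloride, Cc1ccc(cc1)S(=O)(=O)Cl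
Why: tin acetal-catalysed regioselective sulfonylation of a 1,2-diol should tosylate only the primary hydroxyl, the secondary and tertiary hydroxyls being far slower.

Step 10
Reactants: 13 (S)-2,3-dihydroxy-3-methylbutyl 4-methylbenzenesulfonate
Product: 14 (S)-2-(oxiran-2-yl)propan-2-ol
Conditions: K2CO3, MeOH, 0 °C; careful concentration (volatile)
Reagents that add atoms: none
Why: intramolecular Williamson etherification (3-exo-tet) by the secondary oxygen on the CH2OTs carbon closes the epoxide with the C2–O bond intact, hence S is retained, while carbonate at 0 °C should keep Payne migration and oxetane formation by the tertiary hydroxyl negligible.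

Step 11
Reactants: 14 (S)-2-(oxiran-2-yl)propan-2-ol
Product: 15 (S)-triethyl{[2-(oxiran-2-yl)propan-2-yl]oxy}silane
Conditions: TESOTf, 2,6-lutidine, CH2Cl2, −78 °C
Reagents that add atoms: triethylsilyl trifluoromethanesulfonate, CC[Si](CC)(CC)OS(=O)(=O)C(F)(F)F
Why: silylation of a hindered tertiary alcohol with a silyl triflate and a hindered pyridine base is fast at −78 °C, where the buffered terminal epoxide should not be opened.

Step 12
Reactants: 8 1-[6-iodo-2,4-bis(methoxymethoxy)-3-(3-methylbut-2-en-1-yl)phenyl]-3-(4-methoxyphenyl)propan-1-one; 15 (S)-triethyl{[2-(oxiran-2-yl)propan-2-yl]oxy}silane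
Product: 16 (S)-1-[4,6-bis(methoxymethoxy)-5-(3-methylbut-2-en-1-yl)-2-{2-[(triethylsilyl)oxy]propan-2-yl}-2,3-dihydro-1-benzofuran-7-yl]-3-(4-methoxyphenyl)propan-1-one
Conditions: Pd(OAc)2 (10 mol%), XPhos (20 mol%), norbornene (50 mol%), K2CO3 (2 equiv), 15 (2 equiv), NMP, 80 °C, argon
Reagents that add atoms: none
Why: Zerovalent palladium inserts into the C–I bond of 8, norbornene inserts, and the only free ortho C–H (the future C3a) is palladated to give the aryl norbornyl palladacycle of divalent palladium; this opens epoxide 15 at its CH2 terminus (SN2-type oxidative addition to tetravalent palladium), C(sp2)–C(sp3) reductive elimination forms C3a–C3, and norbornene is extruded by β-carbon elimination because both ortho positions are now substituted. The resulting aryl palladium alkoxide closes the dihydrofuran ring by C7a–O1 reductive elimination from a six-membered oxapalladacycle (formally a 5-exo closure by oxygen on the ipso carbon), K2CO3 taking up the HI. This is the known palladium/norbornene (Catellani-type) annulation of ortho-substituted aryl iodides with epoxides to 2,3-dihydrobenzofurans, applied here to an ortho-acyl iodide. No stereocentre is created: only the CH2–O bond of 15 is broken, so C2 keeps the S configuration set in the glycerate. Site selectivity rests on the acyl group blocking one ortho position, on the single remaining ortho C–H and on epoxide opening at the unsubstituted carbon; the trisubstituted prenyl alkene lies para to palladium and is a poor Heck acceptor, and the silyl ether prevents Payne migration of the epoxide under base.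

Step 13
Reactants: 16 (S)-1-[4,6-bis(methoxymethoxy)-5-(3-methylbut-2-en-1-yl)-2-{2-[(triethylsilyl)oxy]propan-2-yl}-2,3-dihydro-1-benzofuran-7-yl]-3-(4-methoxyphenyl)propan-1-one
Product: 17 (S)-1-[4,6-dihydroxy-2-(2-hydroxypropan-2-yl)-5-(3-methylbut-2-en-1-yl)-2,3-dihydro-1-benzofuran-7-yl]-3-(4-methoxyphenyl)propan-1-one (CNP0150199.1)
Conditions: 3 M aq. HCl, MeOH, rt to 40 °C, stopped at full conversion
Reagents that add atoms: none
Why: acid-catalysed methanolysis (acetal and silyl ether cleavage) should remove both MOM groups and the TES group in one operation, as practised for MOM removal from ortho-prenyl phenols, without touching the aryl alkyl ether bond at C2 and hence the stereocentre.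

**Compound list**
1 | 1-iodo-3,5-dimethoxybenzene | COc1cc(I)cc(OC)c1 | starting material
2 | 5-iodobenzene-1,3-diol | Oc1cc(I)cc(O)c1 | intermediate
3 | 3-(4-methoxyphenyl)propanoic acid | COc1ccc(CCC(=O)O)cc1 | starting material
4 | 1-(2,4-dihydroxy-6-iodophenyl)-3-(4-methoxyphenyl)propan-1-one | COc1ccc(CCC(=O)c2c(O)cc(O)cc2I)cc1 | intermediate
5 | 1-[2-hydroxy-6-iodo-4-(2-methylbut-3-yn-2-yloxy)phenyl]-3-(4-methoxyphenyl)propan-1-one | COc1ccc(CCC(=O)c2c(O)cc(OC(C)(C)C#C)cc2I)cc1 | intermediate
6 | 1-[2-hydroxy-6-iodo-4-(2-methylbut-3-en-2-yloxy)phenyl]-3-(4-methoxyphenyl)propan-1-one | COc1ccc(CCC(=O)c2c(O)cc(OC(C)(C)C=C)cc2I)cc1 | intermediate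
7 | 1-[2,4-dihydroxy-6-iodo-3-(3-methylbut-2-en-1-yl)phenyl]-3-(4-methoxyphenyl)propan-1-one | COc1ccc(CCC(=O)c2c(O)c(CC=C(C)C)c(O)cc2I)cc1 | intermediate
8 | 1-[6-iodo-2,4-bis(methoxymethoxy)-3-(3-methylbut-2-en-1-yl)phenyl]-3-(4-methoxyphenyl)propan-1-one | COc1ccc(CCC(=O)c2c(OCOC)c(CC=C(C)C)c(OCOC)cc2I)cc1 | intermediate
9 | methyl (S)-2,2-dimethyl-1,3-dioxolane-4-carboxylate | COC(=O)[C@@H]1COC(C)(C)O1 | starting material
10 | 1-[(S)-2,2-dimethyl-1,3-dioxolan-4-yl]ethan-1-one | CC(=O)[C@@H]1COC(C)(C)O1 | intermediate
11 | (S)-2-(2,2-dimethyl-1,3-dioxolan-4-yl)propan-2-ol | CC(C)(O)[C@@H]1COC(C)(C)O1 | intermediate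
12 | (S)-3-methylbutane-1,2,3-triol | CC(C)(O)[C@@H](O)CO | intermediate
13 | (S)-2,3-dihydroxy-3-methylbutyl 4-methylbenzenesulfonate | CC(C)(O)[C@@H](O)COS(=O)(=O)c1ccc(C)cc1 | intermediate
14 | (S)-2-(oxiran-2-yl)propan-2-ol | CC(C)(O)[C@@H]1CO1 | intermediate
15 | (S)-triethyl{[2-(oxiran-2-yl)propan-2-yl]oxy}silane | CC[Si](CC)(CC)OC(C)(C)[C@@H]1CO1 | intermediate
16 | (S)-1-[4,6-bis(methoxymethoxy)-5-(3-methylbut-2-en-1-yl)-2-{2-[(triethylsilyl)oxy]propan-2-yl}-2,3-dihydro-1-benzofuran-7-yl]-3-(4-methoxyphenyl)propan-1-one | COc1ccc(CCC(=O)c2c(OCOC)c(CC=C(C)C)c(OCOC)c3c2O[C@H](C(C)(C)O[Si](CC)(CC)CC)C3)cc1 | intermediate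
17 | (S)-1-[4,6-dihydroxy-2-(2-hydroxypropan-2-yl)-5-(3-methylbut-2-en-1-yl)-2,3-dihydro-1-benzofuran-7-yl]-3-(4-methoxyphenyl)propan-1-one | COc1ccc(CCC(=O)c2c(O)c(CC=C(C)C)c(O)c3c2O[C@H](C(C)(C)O)C3)cc1 | target

**Step count**
Total: 13 steps. Longest linear sequence: 8 steps (steps 1, 2, 3, 4, 5, 6, 12, 13); the epoxide branch (steps 7 to 11) joins at step 12.

**Steps most likely to fail, with fallbacks**

Step 12. The ortho ketone may divert the catalysis: enolisation and O-chelation at palladium can hold back norbornene extrusion, or ipso termination can occur before the epoxide is engaged at the hindered palladacycle. The fallback sets out from 8 and comes back to the route at 17; it reshapes the blocker into a carbinol silyl ether, an ortho-alkyl aryl iodide of the kind on which this annulation is best behaved. NaBH4 (MeOH, 0 °C to rt) should reduce 8 to racemic 1-[6-iodo-2,4-bis(methoxymethoxy)-3-(3-methylbut-2-en-1-yl)phenyl]-3-(4-methoxyphenyl)propan-1-ol F1. TBSOTf and 2,6-lutidine (CH2Cl2, 0 °C) should convert it into tert-butyl{1-[6-iodo-2,4-bis(methoxymethoxy)-3-(3-methylbut-2-en-1-yl)phenyl]-3-(4-methoxyphenyl)propoxy}dimethylsilane F2. Annulation of F2 with 15 under the conditions of step 12 should give (2S)-7-{1-[(tert-butyldimethylsilyl)oxy]-3-(4-methoxyphenyl)propyl}-4,6-bis(methoxymethoxy)-5-(3-methylbut-2-en-1-yl)-2-{2-[(triethylsilyl)oxy]propan-2-yl}-2,3-dihydro-1-benzofuran F3, as both carbinol epimers. TBAF (THF, rt) should free 1-[(2S)-2-(2-hydroxypropan-2-yl)-4,6-bis(methoxymethoxy)-5-(3-methylbut-2-en-1-yl)-2,3-dihydro-1-benzofuran-7-yl]-3-(4-methoxyphenyl)propan-1-ol F4. Dess–Martin periodinane (NaHCO3, CH2Cl2) should oxidise only the secondary benzylic alcohol to 1-[(2S)-2-(2-hydroxypropan-2-yl)-4,6-bis(methoxymethoxy)-5-(3-methylbut-2-en-1-yl)-2,3-dihydro-1-benzofuran-7-yl]-3-(4-methoxyphenyl)propan-1-one F5, and F5 would lose its two MOM groups with HCl in MeOH as in step 13 to give 17.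

Step 13. Acid may cyclise the prenyl group onto a flanking phenol (chroman formation) or hydrate the alkene before both acetals are cleaved. The fallback sets out from 7 and comes back at 17; it changes the phenol protection so that the end game runs on fluoride. SEMCl and NaH (DMF, 0 °C) should convert 7 into 1-[6-iodo-3-(3-methylbut-2-en-1-yl)-2,4-bis{[2-(trimethylsilyl)ethoxy]methoxy}phenyl]-3-(4-methoxyphenyl)propan-1-one F6. Annulation with 15 as in step 12 should give (S)-1-[5-(3-methylbut-2-en-1-yl)-2-{2-[(triethylsilyl)oxy]propan-2-yl}-4,6-bis{[2-(trimethylsilyl)ethoxy]methoxy}-2,3-dihydro-1-benzofuran-7-yl]-3-(4-methoxyphenyl)propan-1-one F7. TBAF with ethylenediamine as formaldehyde scavenger (DMPU, 60 °C) should then remove both SEM groups and the TES ether without acid and deliver 17.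

Step 5. The allyl unit may migrate to C5 beside iodine instead of C3, or the tertiary allyl ether may fragment with loss of isoprene before the sigmatropic shift. The fallback sets out from 4 and comes back at 7; it replaces the O-alkylation/rearrangement relay (steps 3 to 5) by direct C-prenylation of the phenoxide with prenyl bromide and DBU in THF at rt. C3, flanked by two oxygen donors, is the most nucleophilic ring carbon, and O-prenyl and C5 isomers would be removed by chromatography. No new compound is made on this way (F0).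

**Further compounds**
F1 | step 12 | 1-[6-iodo-2,4-bis(methoxymethoxy)-3-(3-methylbut-2-en-1-yl)phenyl]-3-(4-methoxyphenyl)propan-1-ol (racemic carbinol) | COc1ccc(CCC(O)c2c(OCOC)c(CC=C(C)C)c(OCOC)cc2I)cc1
F2 | step 12 | tert-butyl{1-[6-iodo-2,4-bis(methoxymethoxy)-3-(3-methylbut-2-en-1-yl)phenyl]-3-(4-methoxyphenyl)propoxy}dimethylsilane | COc1ccc(CCC(O[Si](C)(C)C(C)(C)C)c2c(OCOC)c(CC=C(C)C)c(OCOC)cc2I)cc1
F3 | step 12 | (2S)-7-{1-[(tert-butyldimethylsilyl)oxy]-3-(4-methoxyphenyl)propyl}-4,6-bis(methoxymethoxy)-5-(3-methylbut-2-en-1-yl)-2-{2-[(triethylsilyl)oxy]propan-2-yl}-2,3-dihydro-1-benzofuran (both carbinol epimers) | COc1ccc(CCC(O[Si](C)(C)C(C)(C)C)c2c(OCOC)c(CC=C(C)C)c(OCOC)c3c2O[C@H](C(C)(C)O[Si](CC)(CC)CC)C3)cc1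
F4 | step 12 | 1-[(2S)-2-(2-hydroxypropan-2-yl)-4,6-bis(methoxymethoxy)-5-(3-methylbut-2-en-1-yl)-2,3-dihydro-1-benzofuran-7-yl]-3-(4-methoxyphenyl)propan-1-ol (both carbinol epimers) | COc1ccc(CCC(O)c2c(OCOC)c(CC=C(C)C)c(OCOC)c3c2O[C@H](C(C)(C)O)C3)cc1
F5 | step 12 | 1-[(2S)-2-(2-hydroxypropan-2-yl)-4,6-bis(methoxymethoxy)-5-(3-methylbut-2-en-1-yl)-2,3-dihydro-1-benzofuran-7-yl]-3-(4-methoxyphenyl)propan-1-one | COc1ccc(CCC(=O)c2c(OCOC)c(CC=C(C)C)c(OCOC)c3c2O[C@H](C(C)(C)O)C3)cc1
F6 | step 13 | 1-[6-iodo-3-(3-methylbut-2-en-1-yl)-2,4-bis{[2-(trimethylsilyl)ethoxy]methoxy}phenyl]-3-(4-methoxyphenyl)propan-1-one | COc1ccc(CCC(=O)c2c(OCOCC[Si](C)(C)C)c(CC=C(C)C)c(OCOCC[Si](C)(C)C)cc2I)cc1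
F7 | step 13 | (S)-1-[5-(3-methylbut-2-en-1-yl)-2-{2-[(triethylsilyl)oxy]propan-2-yl}-4,6-bis{[2-(trimethylsilyl)ethoxy]methoxy}-2,3-dihydro-1-benzofuran-7-yl]-3-(4-methoxyphenyl)propan-1-one | COc1ccc(CCC(=O)c2c(OCOCC[Si](C)(C)C)c(CC=C(C)C)c(OCOCC[Si](C)(C)C)c3c2O[C@H](C(C)(C)O[Si](CC)(CC)CC)C3)cc1
F0 | step 5 | none | none
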